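Late in the autumn run, at 80.0 s, the readings stood at 0% substrate and 28% tris adduct, so I asked how high the tris adduct curve climbs and when it begins to climb.

in all of them: substrate 0.50 M
- winter: partner 1.1 equiv; run made earlier
- autumn: partner 3.8 equiv; run made earlier
- Wednesday's: partner 0.800 equiv; time 2.5 min
- Tuesday's: partner 1.00 equiv; time 2.5 min
- Saturday's: partner 3.00 equiv; time 2.5 min

| run | time / s | tris adduct / % | substrate / % |
|---|---|---|---|
| winter | 10.0 | 0 | 75 |
| winter | 15.0 | 0 | 60 |
| winter | 20.0 | 0 | 52 |
| winter | 30.0 | 0 | 37 |
| winter | 50.0 | 1 | 17 |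
| winter | 80.0 | 6 | 2 |
| autumn | 10.0 | 3 | 35 |
| autumn | 12.0 | 4 | 28 |
| autumn | 20.0 | 10 | 9 |
| autumn | 30.0 | 14 | 4 |
| autumn | 50.0 | 24 | 1 |
| autumn | 60.0 | 25 | 0 |
| autumn | 80.0 | 28 | 0 |

(standard deviation of a reading: 2 percentage points)



- tris adduct at the end, in percent of the substrate charged, for each flask in turn (Wednesday's, Tuesday's, Saturday's)

The substrate gave me the start of the curve. In the winter run it fell from 75% to 17% of the charge between 10.0 s and 50.0 s, which gives 0.0337 s⁻¹ per equivalent. This clearing constant, the logarithmic fall of substrate per second per equivalent of partner charged, is an apparent pseudo-first-order constant read off scattered readings. Carried to the autumn run, it gave 7.70% substrate at 20.0 s; the reading was 9%, with a scatter of 2 percentage points.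

I put the knee where a tenth of the substrate remains, at 2.3 divided by the constant and the equivalents: 62.0 s for winter and 17.9 s for autumn. Winter tris adduct still read 0% at 30.0 s, before its knee. Autumn read 10% at 20.0 s, just past its knee. The autumn readings then rose 14 points in 30.0 s, but less in the next 30.0 s, only 4 points, so the rise was slowing.

I scaled the last autumn reading with the partner charged. For winter this gave 8.11%, against a reading of 6%. My knees fell at 85.2 s for Wednesday's, 68.2 s for Tuesday's and 22.7 s for Saturday's, and my estimates of tris adduct were 5.89%, 7.37% and 22.1%.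

The forecast gave 6%, 10% and 26%, holding that “tris is disfavoured at low partner”.

The flasks gave 1.90%, 3.48% and 25.0% of tris adduct.

    substrate + by-product → side product B (k = 0.131 L mol⁻¹ s⁻¹)
    partner + first product → bis adduct + by-product (k = 0.0135 L mol⁻¹ s⁻¹)
    substrate + partner → first product + by-product (k = 0.0391 L mol⁻¹ s⁻¹)
    substrate + first product → side product A (k = 0.176 L mol⁻¹ s⁻¹)
    partner + tris adduct → tetra adduct + by-product (k = 0.00110 L mol⁻¹ s⁻¹)
    bis adduct → decomposed reagent (k = 0.0493 s⁻¹)
    partner + bis adduct → tris adduct + by-product (k = 0.242 L mol⁻¹ s⁻¹)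

At the end of Tuesday's flask, first product stood at 9.03%, more than the 3.48% of tris adduct. The clearing constant leaves 0.635% substrate in Tuesday's flask at 2.5 min, and the flask held 0.601%. For Wednesday's flask it leaves 1.75%, and that flask held 1.98%.

All runs were generated by integration on assumed constants; noise was put on by code.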